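Prostanoid numbering is used throughout: C1 is the ester carbon, C5–C7 are the acetoxy carbons, C8–C12 are the ring and C13–C20 are the ω-chain.

## Analysis of the target

- **Skeleton.** Punaglandin 2 (27) has one carbocycle, the cyclopent-2-enone C8–C9–C10–C11–C12 (C9=O, C10–Cl, C10=C11). C8 carries the α-chain. The fully substituted carbinol C12 carries the (Z)-oct-2-enyl ω-chain.
- **Stereocentres.** The SMILES decodes to 5S, 6R, 7R, 8R, 12S. C5–C7 form an all-syn (xylo) triacetoxy triad. C7/C8 stand in an anti-aldol relation. The α-chain at C8 is cis to the C12 hydroxyl and trans to the ω-chain.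
- **Which centres can be corrected.** C12 is quaternary and cannot be corrected once set. C8 is α to C9=O and can be equilibrated. C5–C7 are fixed once made.
- **Sensitive groups.**
  - The C7 acetate is β to C9=O, so E1cB loss of acetic acid gives the cross-conjugated dienone.
  - The α-chloroenone is a Michael acceptor.
  - The skipped Z-olefin C14=C15 rules out late hydrogenation and electrophilic halogenation.
  - A free C5 hydroxyl can lactonise onto the C1 ester.
- **First feature used.** C9=O and C12–O sit 1,4 across C10=C11, and C8 is an sp3 carbon attached to that C4O2 unit. This is the oxidation pattern of a 2-furylcarbinol in which furan C2–C5 are C9–C12 and the carbinol carbon is C8.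
- **Second feature used.** The C5–C7 triad has the configuration of C2–C4 of D-xylose.
- **Difficulty.** The C12 tertiary carbinol must be set in absolute terms next to an epimerisable, elimination-prone C8, and the 6,7-syn relation runs against Felkin control.

## Retrosynthetic reasoning

**27 ⇒ 25.** The three O–acyl bonds are cut last. A C7 acetate cannot survive any enolisation of C9=O, so no operation at C8 may follow its introduction. In 25, O5 and O6 are tied in an isopropylidene acetal, and O7 and O12 are free. The forward step must release two hydroxyls and acylate three secondary ones while leaving the tertiary C12–OH untouched.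

**25 ⇒ 24.** No bond is cut; only C8 is inverted. C8 is the one epimerisable centre, and its target configuration should be the more stable one: α-chain trans to the ω-chain, and O12–H able to hydrogen-bond to O7. The ring-forming step is therefore asked only for the configuration of C12, and C8 follows it by equilibration. This is done while O7 is a hydroxyl, the poorest available leaving group.

**24 ⇒ 21 (key).** The C8–C12 ring bond is cut and the ring oxygen of a furan is reinstated between C9 and C12. The precursor is the flat 3-chloro-5-alkyl-2-furylcarbinol 21. It already holds every carbon of 27, the chlorine at C10 and the Z-olefin, but no ring stereocentre. The forward rearrangement must build the carbocycle, install the C12 oxygen from the aqueous medium, unveil the chloroenone, and relay C7 → C8 → C12 in one electrocyclic event. Cutting C8–C12 removes the quaternary centre, the ring and the enone at once. Cutting C7–C8 would leave all of them to be made separately.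

**21 ⇒ 9 + 19.** The bond between C8 and C9 (furan C2) is cut. The forward reaction is a furyllithium addition to an aldehyde, and its outcome at C8 does not matter because C8 is ionised in the next step. The bromine of 9 fixes the site of metalation next to chlorine, which is what places the chlorine at C10 rather than C11.

**19 ⇒ 17 ⇒ 16 ⇒ 14 ⇒ 10 + 11.**
- C5, C6 and C7 of 19 are C2, C3 and C4 of the pentose in 10; C8 is its C5 and C4 is its C1.
- The C3=C4 bond is cut (Wittig with the three-carbon ylide from 11). This is the only C–C bond the chain needs.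
- The benzyl groups serve only for that step. The hydrogenation that saturates C3=C4 also removes them, before any other olefin is present.
- The 5,6-acetonide is chosen on purpose. A free or ether O5 would cyclise onto the C8 cation of the key step to give a tetrahydrofuran. Within the acetal, that attack would need a bicyclo[2.2.1] oxonium ion.

**9 ⇒ 5 + 7; 5 ⇒ 3 ⇒ 1; 7 ⇒ 6.** The C12–C13 bond is cut: furyllithium alkylation with an allylic bromide of fixed Z geometry. The halogens of 5 are placed by two regiodefined lithiations starting from 1.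

## Alternatives that were turned down

**Alternative 1:** C7–C8, the textbook aldol.
- *Forward key step:* the lithium enolate of the enantiopure silyl ether A1 adds to the diacetoxy aldehyde A2 to give A3. Acetylation and desilylation follow.
- *Why turned down:*
  - Ring and chain each need their own source of chirality, and the tertiary carbinol of A1 gets no relay from anything.
  - The required 6,7-syn relation is anti-Felkin for an α-acyloxy aldehyde, while the 7,8-anti relation is dictated by the cyclic enolate. C7 would therefore be formed against the substrate bias.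
  - The aldolate of A3 sits next to two acetates (acyl migration) and on an E1cB-prone carbon.
  - The sequence to A1 alone costs about as many steps as the whole furan branch plus the ring formation chosen here.

**Alternative 2:** C8–C12 by an ionic aldol.
- *Forward key step:* the 2,5-dialkylfuran A4 (C8 as CH2) is opened oxidatively to the cis-enedione A5, which is closed with mild base.
- *Why turned down:*
  - The relative configuration would be right, but in A5 the C10 chlorine is β to the C12 ketone. It is a vinylogous acid chloride and is lost to any oxygen nucleophile.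
  - The C13 protons are α to a ketone and allylic, so they compete with C8–H. That leads to the regioisomeric ring or to a conjugated olefin.
  - The C8 enolate has O7 as a β-leaving group.
  - Three chemoselectivity problems would fall on one basic step.

**Alternative 3:** C10=C11 by ring-closing metathesis of the acyclic chlorodiene A6.
- *Why turned down:*
  - A6 already contains all five stereocentres. Its C8 lies between a ketone and two β-oxygens, so retro-aldol and elimination threaten it.
  - Its C8/C12 pair would have to come from an acyclic aldol onto a ketone with no controlling element.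
  - The 2-chloro-enone olefin is a reluctant metathesis partner.
  - The C14=C15 olefin can close a six-membered ring with C10.
  - The key step would build one unstrained bond and set no stereocentre.

Key step: step 11

Remark: 10 is taken as a catalogue sugar derivative. If it is not available, it is two routine steps (benzylation, glycoside hydrolysis) from methyl β-D-xylopyranoside.

## Route

**Step 1**
Reactants: 1 3-bromofuran
Product: 3 3-chlorofuran, via furan-3-yllithium 2 (not isolated)
Conditions: n-BuLi, Et2O, −78 °C; C2Cl6, −78 °C → rt; fractional distillation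
Reagents that add atoms: hexachloroethane, ClC(Cl)(Cl)C(Cl)(Cl)Cl
Why: Bromine–lithium exchange followed by electrophilic chlorination; holding 2 at −78 °C prevents its isomerisation to the 2-lithio species.

**Step 2**
Reactants: 3 3-chlorofuran
Product: 5 2-bromo-3-chlorofuran, via (3-chlorofuran-2-yl)lithium 4 (not isolated)
Conditions: LDA (commercial solution), THF, −78 °C; BrCl2C–CCl2Br, −78 → 0 °C
Reagents that add atoms: 1,2-dibromo-1,1,2,2-tetrachloroethane, BrC(Cl)(Cl)C(Cl)(Cl)Br
Why: Directed deprotonation at C2, the position flanked by O and Cl, then electrophilic bromination; the bromine blocks C2 now and marks it for metalation in step 10.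

**Step 3**
Reactants: 6 (Z)-oct-2-en-1-ol
Product: 7 (Z)-1-bromooct-2-ene
Conditions: CBr4, PPh3, CH2Cl2, −20 → 0 °C
Reagents that add atoms: carbon tetrabromide, BrC(Br)(Br)Br
Why: Appel reaction; SN2 displacement at the primary allylic carbon at low temperature should keep the Z geometry.

**Step 4**
Reactants: 5 2-bromo-3-chlorofuran; 7 (Z)-1-bromooct-2-ene
Product: 9 2-bromo-3-chloro-5-[(Z)-oct-2-en-1-yl]furan, via (5-bromo-4-chlorofuran-2-yl)lithium 8 (not isolated)
Conditions: LDA (1.0 equiv), THF, −78 °C; 7, DMPU, −78 → −30 °C
Reagents that add atoms: none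
Why: The only remaining α-proton (C5) is removed, as in the C5 lithiation of 2,3-dihalofurans, and the furyllithium is alkylated by SN2 at the primary allylic bromide without copper, so that SN2′ attack is avoided.

**Step 5**
Reactants: 10 2,3,4-tri-O-benzyl-D-xylopyranose; 11 (2-carboxyethyl)triphenylphosphonium bromide
Product: 14 methyl (3Z,5S,6R,7R)-5,6,7-tris(benzyloxy)-8-hydroxyoct-3-enoate, via sodium 3-(triphenyl-λ5-phosphanylidene)propanoate 12 (not isolated), via (3Z,5S,6R,7R)-5,6,7-tris(benzyloxy)-8-hydroxyoct-3-enoic acid 13 (not isolated)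
Conditions: 11, NaHMDS, THF, −78 → 0 °C; 10, → rt; 1 M HCl work-up; TMSCHN2, PhMe–MeOH, 0 °C
Reagents that add atoms: (trimethylsilyl)diazomethane, C[Si](C)(C)C=[N+]=[N-]
Why: Wittig olefination of a lactol with a carboxylate ylide, as in prostanoid α-chain installation, then esterification; ring opening frees only O8 and adds C1–C3 in one operation, and the olefin geometry is irrelevant.

**Step 6**
Reactants: 14 methyl (3Z,5S,6R,7R)-5,6,7-tris(benzyloxy)-8-hydroxyoct-3-enoate
Product: 16 methyl (5S,6R,7R)-5,6:7,8-bis(isopropylidenedioxy)octanoate, via methyl (5S,6R,7R)-5,6,7,8-tetrahydroxyoctanoate 15 (not isolated)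
Conditions: H2, Pd(OH)2/C, MeOH, rt; filter, concentrate; Me2C(OMe)2, acetone, CSA (cat.), rt
Reagents that add atoms: 2,2-dimethoxypropane, COC(C)(C)OC
Why: One hydrogenation saturates C3=C4 and cleaves the three benzyl ethers; immediate acetalisation gives the only bis-dioxolane possible (a trans-5,6 ring from the threo diol plus the terminal 7,8 ring) before O5 can lactonise.

**Step 7**
Reactants: 16 methyl (5S,6R,7R)-5,6:7,8-bis(isopropylidenedioxy)octanoate
Product: 17 methyl (5S,6S,7R)-7,8-dihydroxy-5,6-(isopropylidenedioxy)octanoate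
Conditions: AcOH–H2O (7:3), rt, stopped at partial conversion, 16 recycled
Reagents that add atoms: none
Why: Selective hydrolysis of a terminal over an internal isopropylidene acetal, standard in carbohydrate chemistry (the change of the C6 descriptor is only a change of CIP priority).

**Step 8**
Reactants: 17 methyl (5S,6S,7R)-7,8-dihydroxy-5,6-(isopropylidenedioxy)octanoate
Product: 18 methyl (5S,6R,7R)-5,6-(isopropylidenedioxy)-7,8-bis(triethylsilyloxy)octanoate
Conditions: TESCl, imidazole, CH2Cl2, 0 °C → rt
Reagents that add atoms: chlorotriethylsilane, CC[Si](Cl)(CC)CC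
Why: Routine bis-silylation; TES is chosen because the next step distinguishes primary from secondary TES ethers.

**Step 9**
Reactants: 18 methyl (5S,6R,7R)-5,6-(isopropylidenedioxy)-7,8-bis(triethylsilyloxy)octanoate
Product: 19 methyl (5S,6R,7S)-5,6-(isopropylidenedioxy)-8-oxo-7-(triethylsilyloxy)octanoate
Conditions: (COCl)2, DMSO, CH2Cl2, −78 → −40 °C; Et3N, −78 °C → 0 °C
Reagents that add atoms: none
Why: Swern conditions oxidise a primary TES ether directly to the aldehyde while the secondary TES ether survives, which saves a deprotection step; C7 is untouched (descriptor change by priority only).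

**Step 10**
Reactants: 9 2-bromo-3-chloro-5-[(Z)-oct-2-en-1-yl]furan; 19 methyl (5S,6R,7S)-5,6-(isopropylidenedioxy)-8-oxo-7-(triethylsilyloxy)octanoate
Product: 21 methyl (5S,6R,7R)-8-{3-chloro-5-[(Z)-oct-2-en-1-yl]furan-2-yl}-8-hydroxy-5,6-(isopropylidenedioxy)-7-(triethylsilyloxy)octanoate (both C8 epimers), via {3-chloro-5-[(Z)-oct-2-en-1-yl]furan-2-yl}lithium 20 (not isolated)
Conditions: 9, n-BuLi, Et2O–THF, −78 °C; 19, −78 °C; AcOH quench at −78 °C
Reagents that add atoms: none
Why: Bromine–lithium exchange at the α-bromide and 1,2-addition; at −78 °C the aldehyde outcompetes the methyl ester, and the C8 configuration is of no consequence because C8 becomes planar in step 11.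

**Step 11**
Reactants: 21 methyl (5S,6R,7R)-8-{3-chloro-5-[(Z)-oct-2-en-1-yl]furan-2-yl}-8-hydroxy-5,6-(isopropylidenedioxy)-7-(triethylsilyloxy)octanoate
Product: 24 methyl (5S,6S,7R,8S,12S,14Z)-10-chloro-7,12-dihydroxy-5,6-(isopropylidenedioxy)-9-oxoprosta-10,14-dien-1-oate (8-epi series), via the 7,8-diol 22 (not isolated), via the 2-alkylidene-5-hydroxy-2,5-dihydrofuran 23 (not isolated)
Conditions: ZnCl2 (2 equiv), 1,4-dioxane–H2O (4:1), 95 °C
Reagents that add atoms: water, O
Why: Piancatelli rearrangement, whose closest precedent is the ZnCl2-promoted conversion of 5-alkyl-2-furylcarbinols into 4-alkyl-4-hydroxy-5-substituted cyclopent-2-enones. The medium strips the TES group (22) and ionises C8–OH to the furan-stabilised cation; water adds at C12, the only open α-carbon (23), and the hemiketal opens to the 9,12-dihydroxypentadienyl cation C8–C12. The single ring closes by a thermal 4π conrotatory electrocyclisation that forms C8–C12, and tautomerisation then unveils C9=O next to C10–Cl. The relative configuration follows from the cation geometry: O12 and C7 both take the outward positions (C7 is held away from the C10 chlorine), so conrotation places them trans and gives 8S together with 12S. The sense of rotation, and with it C12, is controlled by C7: allylic strain against O9 holds C7–H in the cation plane, so the new bond should form anti to the C7–C6 bond (the better σ-donor and the larger group), with the inward C13H2 swinging past the small free O7–H and not past the dioxolane, which for 7R leads to 12S. Only C12 has to be right here, since C8 is corrected in step 12. The substrate secures the other selectivities needed: chlorine stays on the central carbon of the cation, O5 is kept from C8 by the acetal (attack would need a bicyclo[2.2.1] oxonium ion), and the Z-olefin is too short-tethered to reach either cationic terminus.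

**Step 12**
Reactants: 24 methyl (5S,6S,7R,8S,12S,14Z)-10-chloro-7,12-dihydroxy-5,6-(isopropylidenedioxy)-9-oxoprosta-10,14-dien-1-oate
Product: 25 methyl (5S,6S,7R,8R,12S,14Z)-10-chloro-7,12-dihydroxy-5,6-(isopropylidenedioxy)-9-oxoprosta-10,14-dien-1-oate
Conditions: KOAc, MeOH, rt; chromatographic separation, 24 resubmitted
Reagents that add atoms: none
Why: Base-catalysed α-epimerisation under the mild acetate conditions that take 8-iso β-hydroxycyclopentanone prostanoids into the trans series; 25 should be favoured because the two carbon chains become trans and O12–H can hydrogen-bond to O7, and the β-substituents at this stage are hydroxyls, poor E1cB leaving groups.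

**Step 13**
Reactants: 25 methyl (5S,6S,7R,8R,12S,14Z)-10-chloro-7,12-dihydroxy-5,6-(isopropylidenedioxy)-9-oxoprosta-10,14-dien-1-oate
Product: 27 punaglandin 2, methyl (5S,6R,7R,8R,12S,14Z)-5,6,7-triacetoxy-10-chloro-12-hydroxy-9-oxoprosta-10,14-dien-1-oate, via methyl (5S,6R,7R,8R,12S,14Z)-10-chloro-5,6,7,12-tetrahydroxy-9-oxoprosta-10,14-dien-1-oate 26 (not isolated)
Conditions: TFA–H2O–CH2Cl2, 0 °C; co-evaporation with PhMe below rt; Ac2O, pyridine, 0 °C → rt, no DMAP
Reagents that add atoms: acetic anhydride, CC(=O)OC(C)=O
Why: Acetal hydrolysis and immediate acetylation, so that the δ-hydroxy ester has little time to lactonise; pyridine without DMAP acylates the three secondary alcohols, leaves the hindered tertiary C12–OH free and is too weak a base to trigger fast loss of the new C7 acetate.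

## Compound list

1 | 3-bromofuran | Brc1ccoc1 | starting material
2 | furan-3-yllithium | [Li]c1ccoc1 | intermediate
3 | 3-chlorofuran | Clc1ccoc1 | intermediate
4 | (3-chlorofuran-2-yl)lithium | [Li]c1occc1Cl | intermediate
5 | 2-bromo-3-chlorofuran | Brc1occc1Cl | intermediate
6 | (Z)-oct-2-en-1-ol | CCCCC/C=C\CO | starting material
7 | (Z)-1-bromooct-2-ene | CCCCC/C=C\CBr | intermediate
8 | (5-bromo-4-chlorofuran-2-yl)lithium | [Li]c1cc(Cl)c(Br)o1 | intermediate
9 | 2-bromo-3-chloro-5-[(Z)-oct-2-en-1-yl]furan | CCCCC/C=C\Cc1cc(Cl)c(Br)o1 | intermediate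
10 | 2,3,4-tri-O-benzyl-D-xylopyranose (anomers) | OC1OC[C@@H](OCc2ccccc2)[C@H](OCc2ccccc2)[C@H]1OCc1ccccc1 | starting material
11 | (2-carboxyethyl)triphenylphosphonium bromide | OC(=O)CC[P+](c1ccccc1)(c1ccccc1)c1ccccc1.[Br-] | starting material
12 | sodium 3-(triphenyl-λ5-phosphanylidene)propanoate | [Na+].[O-]C(=O)CC=P(c1ccccc1)(c1ccccc1)c1ccccc1 | intermediate
13 | (3Z,5S,6R,7R)-5,6,7-tris(benzyloxy)-8-hydroxyoct-3-enoic acid | OC[C@@H](OCc1ccccc1)[C@H](OCc1ccccc1)[C@H](/C=C\CC(O)=O)OCc1ccccc1 | intermediate
14 | methyl (3Z,5S,6R,7R)-5,6,7-tris(benzyloxy)-8-hydroxyoct-3-enoate | OC[C@@H](OCc1ccccc1)[C@H](OCc1ccccc1)[C@H](/C=C\CC(=O)OC)OCc1ccccc1 | intermediate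
15 | methyl (5S,6R,7R)-5,6,7,8-tetrahydroxyoctanoate | OC[C@@H](O)[C@H](O)[C@H](CCCC(=O)OC)O | intermediate
16 | methyl (5S,6R,7R)-5,6:7,8-bis(isopropylidenedioxy)octanoate | C1OC(C)(C)O[C@H]1[C@@H]2OC(C)(C)O[C@H]2CCCC(=O)OC | intermediate
17 | methyl (5S,6S,7R)-7,8-dihydroxy-5,6-(isopropylidenedioxy)octanoate | OC[C@@H](O)[C@@H]1OC(C)(C)O[C@H]1CCCC(=O)OC | intermediate
18 | methyl (5S,6R,7R)-5,6-(isopropylidenedioxy)-7,8-bis(triethylsilyloxy)octanoate | CC[Si](CC)(CC)OC[C@@H](O[Si](CC)(CC)CC)[C@@H]1OC(C)(C)O[C@H]1CCCC(=O)OC | intermediate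
19 | methyl (5S,6R,7S)-5,6-(isopropylidenedioxy)-8-oxo-7-(triethylsilyloxy)octanoate | O=C[C@@H](O[Si](CC)(CC)CC)[C@@H]1OC(C)(C)O[C@H]1CCCC(=O)OC | intermediate
20 | {3-chloro-5-[(Z)-oct-2-en-1-yl]furan-2-yl}lithium | CCCCC/C=C\Cc1cc(Cl)c([Li])o1 | intermediate
21 | furylcarbinol, 7-O-TES, 5,6-acetonide, both C8 epimers | CCCCC/C=C\Cc1cc(Cl)c(o1)C(O)[C@@H](O[Si](CC)(CC)CC)[C@@H]1OC(C)(C)O[C@H]1CCCC(=O)OC | intermediate
22 | furyl 7,8-diol, 5,6-acetonide, both C8 epimers | CCCCC/C=C\Cc1cc(Cl)c(o1)C(O)[C@@H](O)[C@@H]1OC(C)(C)O[C@H]1CCCC(=O)OC | intermediate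
23 | 2-alkylidene-3-chloro-5-hydroxy-5-[(Z)-oct-2-enyl]-2,5-dihydrofuran (C12 hemiketal) | CCCCC/C=C\CC1(O)C=C(Cl)C(O1)=C[C@@H](O)[C@@H]1OC(C)(C)O[C@H]1CCCC(=O)OC | intermediate
24 | methyl (5S,6S,7R,8S,12S,14Z)-10-chloro-7,12-dihydroxy-5,6-(isopropylidenedioxy)-9-oxoprosta-10,14-dien-1-oate | CCCCC/C=C\C[C@@]1(O)C=C(Cl)C(=O)[C@H]1[C@@H](O)[C@@H]2OC(C)(C)O[C@H]2CCCC(=O)OC | intermediate
25 | methyl (5S,6S,7R,8R,12S,14Z)-10-chloro-7,12-dihydroxy-5,6-(isopropylidenedioxy)-9-oxoprosta-10,14-dien-1-oate | CCCCC/C=C\C[C@@]1(O)C=C(Cl)C(=O)[C@@H]1[C@@H](O)[C@@H]2OC(C)(C)O[C@H]2CCCC(=O)OC | intermediate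
26 | methyl (5S,6R,7R,8R,12S,14Z)-10-chloro-5,6,7,12-tetrahydroxy-9-oxoprosta-10,14-dien-1-oate | CCCCC/C=C\C[C@@]1(O)C=C(Cl)C(=O)[C@@H]1[C@@H](O)[C@H](O)[C@H](CCCC(=O)OC)O | intermediate
27 | punaglandin 2 | CCCCC/C=C\C[C@@]1(O)C=C(Cl)C(=O)[C@@H]1[C@@H](OC(C)=O)[C@H](OC(C)=O)[C@H](CCCC(=O)OC)OC(C)=O | target

## Step count and least certain steps

Total: 13 steps. Longest linear sequence: 9 steps (steps 5–13). The furan branch (steps 1, 2, 4, then 10–13) is 7 steps long.

**Step 11 (key step).**
- *What may go wrong:*
  - Ionisation at C8 is slowed by the C10 chlorine and by O7. Forcing conditions may then cleave the 5,6-acetal, after which O5 traps the cation.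
  - The cation may lose the C7 proton, which is a glycol-to-ketone dehydration.
  - The sense of conrotation rests on a conformational model at C7. The model may give poor, or the opposite, facial selectivity at C12.
- *Fallback (known chemistry, ring and chain made separately):* it sets out from 20 (generated from 9 as in step 10) and from 17, and returns at 25.
  - 20 is quenched with paraformaldehyde to give the primary furfuryl alcohol F1.
  - Piancatelli rearrangement of F1 carries no side-chain oxygen and no stereochemical demand. It gives the racemic hydroxy-enone F2, which is silylated to F3.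
  - Periodate cleavage of 17 gives the acetonide aldehyde F4.
  - The lithium enolate of F3 is added to F4, and the (7R,8R,12S) diastereomer F5 is separated from its isomers.
  - HF·pyridine on F5 gives 25.

**Step 12.**
- *What may go wrong:* the equilibrium may favour 25 only weakly. Prolonged exposure may cause retro-aldol cleavage at C7–C8 or slow elimination of O7.
- *Fallback (kinetic instead of thermodynamic control):* it sets out from 24 and returns at 25.
  - Soft enolisation with TESOTf/Et3N gives the tris-silyl 5,5-disubstituted cyclopentadiene F6 without a free enolate.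
  - Buffered HF·pyridine then protonates C8 from the face opposite the bulky C12–OTES. This places the α-chain cis to O12. The same reagent removes all silyl groups to give 25.

**Step 5.**
- *What may go wrong:* the β-carboxylate ylide can fragment by retro-Michael loss of triphenylphosphine before it meets the small equilibrium amount of open aldehyde. The excess base may epimerise C5 or eliminate the β-benzyloxy group.
- *Fallback:* it sets out from 10 and returns at 16.
  - Methylenation with Ph3P=CH2 gives the terminal alkene F7.
  - Cross metathesis with methyl but-3-enoate gives the (E)-isomer F8.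
  - F8 enters the conditions of step 6 unchanged and gives 16.

**Step 4.**
- *What may go wrong:* bromine–lithium scrambling (halogen dance) of 8 may occur while the alkylation warms up. There may be partial SN2′ attack or loss of the Z geometry in the allylic bromide.
- *Fallback (silicon instead of bromine as blocking group):* it sets out from 3 and 7 and returns at 20, hence at 21.
  - 3 is lithiated with LDA and silylated to F9.
  - F9 is lithiated at C5 with s-BuLi and alkylated with 7 to give F10.
  - TBAF removes the silyl group to give F11.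
  - The only α-proton of F11 lies next to chlorine, and LDA removes it to give 20.

## Further compounds

F1 | step 11 | {3-chloro-5-[(Z)-oct-2-en-1-yl]furan-2-yl}methanol | CCCCC/C=C\Cc1cc(Cl)c(CO)o1
F2 | step 11 | rac-2-chloro-4-hydroxy-4-[(Z)-oct-2-en-1-yl]cyclopent-2-en-1-one | CCCCC/C=C\CC1(O)C=C(Cl)C(=O)C1
F3 | step 11 | rac-2-chloro-4-[(Z)-oct-2-en-1-yl]-4-(triethylsilyloxy)cyclopent-2-en-1-one | CCCCC/C=C\CC1(O[Si](CC)(CC)CC)C=C(Cl)C(=O)C1
F4 | step 11 | methyl (5S,6R)-5,6-(isopropylidenedioxy)-7-oxoheptanoate | O=C[C@@H]1OC(C)(C)O[C@H]1CCCC(=O)OC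
F5 | step 11 | 12-O-triethylsilyl ether of 25 | CCCCC/C=C\C[C@@]1(O[Si](CC)(CC)CC)C=C(Cl)C(=O)[C@@H]1[C@@H](O)[C@@H]2OC(C)(C)O[C@H]2CCCC(=O)OC
F6 | step 12 | 7,9,12-tris(triethylsilyloxy)cyclopenta-8,10-diene derived from 24 | CCCCC/C=C\C[C@@]1(O[Si](CC)(CC)CC)C=C(Cl)C(O[Si](CC)(CC)CC)=C1[C@@H](O[Si](CC)(CC)CC)[C@@H]2OC(C)(C)O[C@H]2CCCC(=O)OC
F7 | step 5 | (2R,3R,4S)-2,3,4-tris(benzyloxy)hex-5-en-1-ol | OC[C@@H](OCc1ccccc1)[C@H](OCc1ccccc1)[C@H](C=C)OCc1ccccc1
F8 | step 5 | methyl (3E,5S,6R,7R)-5,6,7-tris(benzyloxy)-8-hydroxyoct-3-enoate | OC[C@@H](OCc1ccccc1)[C@H](OCc1ccccc1)[C@H](/C=C/CC(=O)OC)OCc1ccccc1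
F9 | step 4 | (3-chlorofuran-2-yl)trimethylsilane | C[Si](C)(C)c1occc1Cl
F10 | step 4 | {3-chloro-5-[(Z)-oct-2-en-1-yl]furan-2-yl}trimethylsilane | CCCCC/C=C\Cc1cc(Cl)c([Si](C)(C)C)o1
F11 | step 4 | 4-chloro-2-[(Z)-oct-2-en-1-yl]furan | CCCCC/C=C\Cc1cc(Cl)co1
A1 | alternative 1 | (S)-4-(tert-butyldimethylsilyloxy)-2-chloro-4-[(Z)-oct-2-en-1-yl]cyclopent-2-en-1-one | CCCCC/C=C\C[C@@]1(O[Si](C)(C)C(C)(C)C)C=C(Cl)C(=O)C1
A2 | alternative 1 | methyl (5S,6R)-5,6-diacetoxy-7-oxoheptanoate | O=C[C@H](OC(C)=O)[C@H](CCCC(=O)OC)OC(C)=O
A3 | alternative 1 | 7-hydroxy-12-O-TBS aldol adduct (5,6-diacetate) | CCCCC/C=C\C[C@@]1(O[Si](C)(C)C(C)(C)C)C=C(Cl)C(=O)[C@@H]1[C@@H](O)[C@H](OC(C)=O)[C@H](CCCC(=O)OC)OC(C)=O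
A4 | alternative 2 | 3-chloro-2,5-dialkylfuran with C8 as CH2 (7-OH, 5,6-acetonide) | CCCCC/C=C\Cc1cc(Cl)c(C[C@@H](O)[C@@H]2OC(C)(C)O[C@H]2CCCC(=O)OC)o1
A5 | alternative 2 | 10-chloro-9,12-dioxo cis-enedione | CCCCC/C=C\CC(=O)/C=C(Cl)\C(=O)C[C@@H](O)[C@@H]1OC(C)(C)O[C@H]1CCCC(=O)OC
A6 | alternative 3 | acyclic 10-chloro-9-oxo-12-hydroxy-12-vinyl diene (10,11-seco, two terminal CH2) | CCCCC/C=C\C[C@@](O)(C=C)[C@H](C(=O)C(Cl)=C)[C@@H](OC(C)=O)[C@H](OC(C)=O)[C@H](CCCC(=O)OC)OC(C)=O
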